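**Conventions used throughout**

- Numbering (2,3‑seco‑labdane): carbocycle C5–C6–C7–C8–C9–C10; lactone C10–C1–C2(=O)–O–C8; C3 = CO2H on C4 (CH3‑18/19); side chain C11–C16 on C9; CH3‑17 on C8, CH3‑20 on C10.
- "Top face" of the carbocycle = the face carrying C1 (on C10) and C4 (on C5); "bottom face" = the face carrying CH3‑20 and H‑5.
- Remark (assumption): the target, a γ‑hydroxy acid (C3 acid / 6‑OH) that is not lactonised in the given structure, is assumed to survive liberation and work‑up near neutral pH.

## Analysis of the target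

The core is a 2‑oxabicyclo[3.3.1]nonan‑3‑one: a cyclohexane (C5–C10) bridged across C10 and C8 by the lactone arm C1–C2(=O)–O. There are seven stereocentres: C5, C6, C8, C9, C10 on the ring (C8 and C10 quaternary), the carbinol C11, and the tertiary allylic carbinol C13. All five functional ring substituents (C1, C4, O6, O8, C11) lie on the top face; only CH3‑17, CH3‑20 and hydrogens lie on the bottom face. C11 therefore sits between two quaternary carbons on the more hindered face. The feature that decides the strategy is the vicinal pair C10/C5: it carries two cis carboxyl‑terminated arms, C10–C1–C2 and C5–C4(Me)2–C3, so C2 and C3 are the two ends of a six‑membered ring (C10, C1, C2, C3, C4, C5) that has been cut at C2–C3. The rest of the carbocycle (C6 and C9 para to each other, methyls on C8 and C10) has the substitution pattern of 2,6‑dimethyl‑1,4‑benzoquinone. Sensitive points are the γ‑hydroxy acid (lactonisation onto O6), the lactone carbonyl flanked by 6‑OH and 11‑OH (acyl migration), the acid‑labile tertiary allylic alcohol, and the vinyl group, which rules out hydrogenolysis and unselective alkene cleavage. The difficulty lies in the contiguous array C4(q)–C5–C10(q)–C9–C8(q), the concave placement of C11, and the remote C13.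

## Retrosynthetic reasoning

**23 ⇐ 22 ⇐ 21 ⇐ 20 (C8–O bond).** The lactone oxygen must be cis to C1. Closing the C8–O bond from the C2 carboxylate onto a C7=C8 alkene (iodolactonisation, then reductive removal of iodine) makes this automatic. It sets C8, leaves C7 as CH2 and leaves the C3 acid free, as in the target. Fluoride desilylation is the last step so that the 6‑OH is never free before the C3 acid exists.

**20 ⇐ 17 (C2=C3 scission).** Both carboxyl groups are taken from one ring: ring A of cis‑decalin 17, whose C2=C3 bond is a silyl enol ether. This is the most electron‑rich alkene in the molecule, so it can be cut in the presence of C7=C8 and the vinyl group. It also gives C2 and C3 at different oxidation levels. Until then the two acids are hidden as a hydrocarbon ring that tolerates hydrides, bases and organolithiums.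

**17 ⇐ 16 ⇐ 15 ⇐ 14 (C12/C13).** The C13 carbinol is made from the C12=C13 alkene of dienyl carbinol 14 by hydroxyl‑directed epoxidation and directed hydride opening at C12. C13 is thus relayed from C11 by allylic 1,3‑strain rather than set by a second chiral reagent.

**14 ⇐ 13 ⇐ 9 + 12 (C9–C11 bond).** The bond is cut between C9 and C11 because intermolecular C–C formation on the top face of C9 is sterically disfavoured. A [2,3]‑Wittig rearrangement of ether 13 delivers C11 intramolecularly from a top‑face C7 oxygen. In one event it sets C9 and C11, returns the alkene to C7=C8 for the later lactonisation, and removes the C7 oxygen.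

**9 ⇐ 8 ⇐ 7 ⇐ 6 ⇐ 5 (oxygen from C9 to C7).** The quinone‑derived C9 oxygen is not needed in the target. It is used to drive a radical epoxide opening that leaves a top‑face C7 hydroxyl and the C8=C9 alkene. The epoxide oxygen is placed on the top face by the two cis hydroxyls of diol 5.

**5 ⇐ 4.** Hydride from the convex face of the cis‑fused ene‑dione 4 sets C6 and gives the cis diol.

**4 ⇐ 2 + 3 (C1–C10 and C4–C5).** The cis‑decalin is cut into diene 2 and quinone 3. The forward Diels–Alder reaction forms the quaternary C10, the C4(q)–C5 bond and the C5/C10 relationship in one step from two achiral components, and is the only step that needs an external source of chirality. 2 comes from 1 in one step; bromide 12 comes from enynol 10 via dienol 11.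

## Alternatives that were turned down

**Alternative 1:** (the textbook one) C2–C3 oxidative scission of an intact chiral‑pool labdane decalin, then lactonisation of the C2 acid onto the 8‑hydroxyl. Forward key step: cleavage of a ring‑A 2,3‑dioxygenated trans‑decalin. Turned down on structure: a trans‑A/B labdane has C1 and C4 trans across C10–C5 and has CH3‑20, CH3‑17 and C11 on one face. Scission can therefore only lead to the 8,10‑bis‑epimer A1, not to the target, which needs C1 cis to C4 and C11 anti to both methyls. Correcting two ring centres, one of them quaternary, and adding oxygen at C2, C3, C6 and C11 of an unfunctionalised decalin would cost more than a de novo route.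

**Alternative 2:** C4–C5 disconnection by Ireland–Claisen rearrangement of a C7 allylic isobutyrate (1,3‑chirality transfer C7→C5), then iodolactonisation of the new acid onto C6. Forward key step: the [3,3] shift. Turned down because the sequence ends in the C3→O6 γ‑lactone A2. Its selective opening beside the δ‑lactone is not credible: hydroxide attacks the unhindered C2 carbonyl first, and re‑acidification recloses the gem‑dimethyl γ‑lactone. The quaternary C10 would also still need a conjugate addition onto a fully substituted carbon.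

**Alternative 3:** single‑atom insertion: Baeyer–Villiger oxidation of bicyclo[3.2.1]octan‑6‑one A3, with migration of the bridgehead C8 to give the C2–O–C8 lactone. Forward key step: the oxygen insertion. Turned down on step economy: the insertion is reliable, but A3 carries the same five ring stereocentres on a bridged carbocycle with two bridgehead methyls and no short access. It replaces the easiest bond of the target (a lactone C–O) and solves none of the hard ones.

Key step: step 2

## Route

Step 1
Reactants: 1 4‑methylpent‑3‑en‑2‑one (mesityl oxide)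
Product: 2 triisopropyl[(4‑methylpenta‑1,3‑dien‑2‑yl)oxy]silane
Conditions: LDA, THF, −78 °C; TIPSOTf, −78 → 0 °C
Reagents that add atoms: triisopropylsilyl trifluoromethanesulfonate, CC(C)[Si](OS(=O)(=O)C(F)(F)F)(C(C)C)C(C)C
Why: Kinetic deprotonation of the α′‑methyl group gives the cross‑conjugated lithium enolate, which is silylated on oxygen (silyl enol ether formation).

Step 2
Reactants: 2 triisopropyl[(4‑methylpenta‑1,3‑dien‑2‑yl)oxy]silane; 3 2,6‑dimethyl‑1,4‑benzoquinone
Product: 4 (4aS,8aR)‑2,5,5,8a‑tetramethyl‑7‑(triisopropylsilyloxy)‑4a,5,8,8a‑tetrahydronaphthalene‑1,4‑dione (cis‑fused; labdane C6/C9 dione, Δ7, C2=C3 silyl enol ether)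
Conditions: (S)‑o‑tolyl‑diphenylprolinol oxazaborolidine·HNTf2 (20 mol %), CH2Cl2, −78 → −20 °C (the catalyst antipode is used if the opposite facial sense is found)
Reagents that add atoms: none
Why: The cationic oxazaborolidine binds 3 at the carbonyl flanked by two ring C–H (future C6), which makes the methyl‑bearing β‑carbon (C10) the electrophilic centre; the nucleophilic CH2 terminus (C1) of the 2‑silyloxydiene bonds there and the CMe2 terminus (C4) closes on C5, a Lewis‑acid‑catalysed, strongly asynchronous normal‑demand Diels–Alder reaction. The closest known reaction type is the protonated‑oxazaborolidine‑catalysed enantioselective Diels–Alder reaction of methyl‑substituted 1,4‑benzoquinones with 2‑silyloxybutadienes. Ring A (C10–C1–C2–C3–C4–C5) is closed by [4+2] cycloaddition, suprafacial on both partners, so C1 and C4 end cis on the C10–C5 bond, which fixes the relative configuration of quaternary C10 and of C5. Their absolute configuration is set by the catalyst, whose aryl group shields one face of the bound enone. The regioselectivity that is needed (C1 to C10, C4 to C5) is secured electronically by the siloxy group and the coordinated carbonyl and sterically because the other orientation would join two fully substituted carbons. Site selectivity is not an issue, since the two quinone C=C bonds are homotopic and the ene‑dione product is a poorer dienophile than 3. The cis‑methyl group of 2 disfavours the s‑cis conformer and is the main threat to rate; if bond formation becomes stepwise (Mukaiyama–Michael, then ring closure) the same product results because C4 carries two identical methyl groups. The step forms C1–C10 and C4–C5, creates C10 and C5, and delivers every ring‑B carbon with oxygen already at C6.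

Step 3
Reactants: 4 cis‑fused ene‑dione
Product: 5 (1S,4R,4aS,8aR)‑2,5,5,8a‑tetramethyl‑7‑(triisopropylsilyloxy)‑1,4,4a,5,8,8a‑hexahydronaphthalene‑1,4‑diol (labdane 6,9‑diol, both OH on the top face)
Conditions: NaBH4, CeCl3·7H2O, MeOH/THF, −78 °C
Reagents that add atoms: none
Why: Luche 1,2‑reduction of both enone carbonyls; hydride should enter from the convex bottom face of the cis‑fused bicycle, so both hydroxyls point to the top face and C6 is set in its final configuration.

Step 4
Reactants: 5 cis ene‑1,4‑diol
Product: 6 7,8‑epoxide of 5 with the epoxide oxygen on the top face (syn to both hydroxyls)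
Conditions: VO(acac)2 (cat.), t‑BuOOH, CH2Cl2, 0 °C
Reagents that add atoms: tert‑butyl hydroperoxide, CC(C)(C)OO
Why: Vanadium‑catalysed hydroxyl‑directed epoxidation; both allylic hydroxyls lie on the top face and deliver oxygen syn, placing the future C7 oxygen on the top face, while the undirected ring‑A enol ether should react far more slowly.

Step 5
Reactants: 6 epoxy diol
Product: 7 6‑O‑tert‑butyldimethylsilyl ether of 6 (9‑OH free)
Conditions: TBSCl, imidazole, DMF, 0 °C
Reagents that add atoms: tert‑butyldimethylsilyl chloride, CC(C)(C)[Si](C)(C)Cl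
Why: Selective silylation; the C6 hydroxyl is the accessible one, whereas the C9 hydroxyl lies between the quaternary C10 and the fully substituted epoxide carbon C8.

Step 6
Reactants: 7 mono‑silyl ether
Product: 8 9‑O‑[(methylsulfanyl)carbonothioyl] derivative (S‑methyl xanthate) of 7
Conditions: NaH, CS2, THF, 0 °C; MeI, 0 °C → rt
Reagents that add atoms: carbon disulfide, S=C=S; iodomethane, CI
Why: Xanthate formation for Barton–McCombie deoxygenation; the alkoxide is cis to the epoxide and cannot undergo Payne rearrangement.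

Step 7
Reactants: 8 xanthate
Product: 9 allylic alcohol: 6‑OTBS (top), 7‑OH (top), C8(Me)=C9H, ring‑A enol ether intact
Conditions: Bu3SnH (excess, high concentration), AIBN, toluene, 90 °C
Reagents that add atoms: none
Why: Barton–McCombie C–O homolysis gives the C9 radical, an epoxy‑carbinyl radical that opens by C8–O scission to the C8=C9 alkene and a C7 alkoxy radical, which the stannane reduces; the C7–O bond is never broken, so the hydroxyl keeps the top‑face configuration of the epoxide.

Step 8
Reactants: 10 (2E)‑3‑methylpent‑2‑en‑4‑yn‑1‑ol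
Product: 11 (2E)‑3‑methylpenta‑2,4‑dien‑1‑ol
Conditions: H2 (1 atm), Lindlar catalyst, quinoline, EtOAc, 0 °C
Reagents that add atoms: none
Why: Lindlar semi‑hydrogenation of the terminal alkyne; the trisubstituted E‑alkene is untouched.

Step 9
Reactants: 11 (2E)‑3‑methylpenta‑2,4‑dien‑1‑ol
Product: 12 (3E)‑5‑bromo‑3‑methylpenta‑1,3‑diene
Conditions: PBr3, pyridine (cat.), Et2O, −20 °C; used at once
Reagents that add atoms: phosphorus tribromide, BrP(Br)Br
Why: SN2 bromination of the primary allylic alcohol at low temperature, which should preserve the E geometry.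

Step 10
Reactants: 9 allylic alcohol; 12 (3E)‑5‑bromo‑3‑methylpenta‑1,3‑diene
Product: 13 7‑O‑[(2E)‑3‑methylpenta‑2,4‑dienyl] ether of 9
Conditions: NaH added to 9 and 12 with Bu4NI (cat.), THF/DMF, 0 °C
Reagents that add atoms: none
Why: Williamson etherification with a reactive primary allylic bromide; the bromide is present from the start so that the alkoxide is trapped before 1,2‑silyl migration from O6 can occur.

Step 11
Reactants: 13 bis‑allylic ether
Product: 14 homoallylic alcohol: C9 bears H (bottom) and C11 (top); (11S)‑OH; C11–CH=C(CH3)–CH=CH2 (E); C7=C8 alkene; 6‑OTBS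
Conditions: n‑BuLi, THF, −78 → −30 °C; NH4Cl (aq)
Reagents that add atoms: none
Why: [2,3]‑Wittig rearrangement of the α‑oxy pentadienyl anion through a five‑membered envelope transition state; it is suprafacial, so C11 is delivered to C9 on the face of the C7–O bond (top), and the dienyl group should sit exo, away from the ring and its C10 substituents, which corresponds to 11S. The C7 oxygen becomes the C11 hydroxyl and the alkene returns to C7=C8.

Step 12
Reactants: 14 dienyl carbinol
Product: 15 12,13‑epoxide of 14 (threo; epoxide oxygen on the face of the C11–OH in the H‑eclipsed conformer)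
Conditions: VO(acac)2 (cat.), t‑BuOOH, CH2Cl2, 0 °C
Reagents that add atoms: tert‑butyl hydroperoxide, CC(C)(C)OO
Why: Hydroxyl‑directed epoxidation of the allylic C12=C13 bond only; the methyl group cis to C11 imposes allylic 1,3‑strain, so the carbinol hydrogen eclipses the alkene and oxygen is delivered threo, a preference the bulky C9 residue on the other face should reinforce; with the E‑alkene this corresponds to 13R after opening.

Step 13
Reactants: 15 epoxy alcohol
Product: 16 (11S,13R)‑11,13‑diol with the C13 vinyl carbinol (C12 = CH2)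
Conditions: Red‑Al, THF, 0 °C → rt; Rochelle salt work‑up
Reagents that add atoms: none
Why: Alkoxide‑directed intramolecular hydride delivery to C12 of the 2,3‑epoxy alcohol gives the 1,3‑diol; the C13–O bond is not touched, so its configuration is retained.

Step 14
Reactants: 16 diol
Product: 17 11,13‑bis(triethylsilyl) ether of 16
Conditions: TESOTf, 2,6‑lutidine, CH2Cl2, −78 → 0 °C
Reagents that add atoms: triethylsilyl trifluoromethanesulfonate, CC[Si](CC)(CC)OS(=O)(=O)C(F)(F)F
Why: Silylation of the hindered secondary and the tertiary hydroxyl, so that neither takes part in iodocyclisation or acyl migration later.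

Step 15
Reactants: 17 tris‑silyl ether with ring‑A silyl enol ether
Product: 20 2,3‑seco diacid (C10–CH2–CO2H and C5–C(CH3)2–CO2H; C7=C8 alkene; 6‑OTBS; 11,13‑OTES), via silyl ester aldehyde 18 (not isolated), via silyl ester acid 19 (not isolated)
Conditions: O3 (1.0 equiv, Sudan Red 7B end point), CH2Cl2/MeOH, −78 °C; Me2S; then NaClO2, NaH2PO4, 2‑methyl‑2‑butene, t‑BuOH/H2O, 0 °C → rt; then K2CO3, MeOH/H2O, rt; acidify to pH 4
Reagents that add atoms: ozone, [O-][O+]=O; sodium chlorite, [Na+].[O-]Cl=O
Why: Ozone should cleave the silyl enol ether, by far the most electron‑rich alkene, before the hindered C7=C8 bond or the oxygen‑deactivated vinyl group, giving the C2 silyl ester and the C3 aldehyde; Pinnick oxidation of the non‑enolisable aldehyde and mild methanolysis of the silyl ester then give the diacid.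

Step 16
Reactants: 20 diacid
Product: 21 iodolactone: C2(=O)–O–C8 lactone (oxygen on the top face of C8), iodine on the bottom face of C7, C3 acid free
Conditions: I2, NaHCO3, MeCN/H2O, 0 °C, dark
Reagents that add atoms: iodine, II
Why: Iodolactonisation; only the C2 carboxylate can reach the tertiary (Markovnikov) carbon C8 through a six‑membered ring, and because it is tethered on the top face of C10 it must form the C8–O bond on that face, anti to the iodonium, which sets C8. The C3 carboxylate could reach only the secondary carbon C7.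

Step 17
Reactants: 21 iodolactone
Product: 22 6‑O‑TBS‑11,13‑bis‑O‑TES derivative of the target
Conditions: Bu3SnH, AIBN, toluene, 80 °C
Reagents that add atoms: none
Why: Radical reductive deiodination at C7, which is not a stereocentre in the product.

Step 18
Reactants: 22 tris‑silyl ether
Product: 23 target, CNP0297019.1
Conditions: HF·pyridine, pyridine, THF, 0 °C → rt; pH 6 phosphate buffer work‑up
Reagents that add atoms: none
Why: Fluoride‑mediated cleavage of the three silyl ethers under buffered, only weakly acidic conditions that should leave the tertiary allylic alcohol, the lactone and the free γ‑hydroxy acid unchanged.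

## Compound list

1 | 4‑methylpent‑3‑en‑2‑one | CC(=O)C=C(C)C | starting material
2 | triisopropyl[(4‑methylpenta‑1,3‑dien‑2‑yl)oxy]silane | C=C(O[Si](C(C)C)(C(C)C)C(C)C)C=C(C)C | intermediate
3 | 2,6‑dimethyl‑1,4‑benzoquinone | CC1=CC(=O)C=C(C)C1=O | starting material
4 | (4aS,8aR)‑2,5,5,8a‑tetramethyl‑7‑(triisopropylsilyloxy)‑4a,5,8,8a‑tetrahydronaphthalene‑1,4‑dione | C[C@@]12CC(O[Si](C(C)C)(C(C)C)C(C)C)=CC(C)(C)[C@@H]1C(=O)C=C(C)C2=O | intermediate
5 | (1S,4R,4aS,8aR)‑2,5,5,8a‑tetramethyl‑7‑(triisopropylsilyloxy)‑1,4,4a,5,8,8a‑hexahydronaphthalene‑1,4‑diol | C[C@@]12CC(O[Si](C(C)C)(C(C)C)C(C)C)=CC(C)(C)[C@@H]1[C@H](O)C=C(C)[C@@H]2O | intermediate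
6 | top‑face 7,8‑epoxide of 5 (syn to both hydroxyls) | C[C@@]12CC(O[Si](C(C)C)(C(C)C)C(C)C)=CC(C)(C)[C@@H]1[C@H](O)[C@@H]3O[C@]3(C)[C@@H]2O | intermediate
7 | 6‑O‑TBS ether of 6 | C[C@@]12CC(O[Si](C(C)C)(C(C)C)C(C)C)=CC(C)(C)[C@@H]1[C@H](O[Si](C)(C)C(C)(C)C)[C@@H]3O[C@]3(C)[C@@H]2O | intermediate
8 | 9‑O‑(S‑methyl xanthate) of 7 | C[C@@]12CC(O[Si](C(C)C)(C(C)C)C(C)C)=CC(C)(C)[C@@H]1[C@H](O[Si](C)(C)C(C)(C)C)[C@@H]3O[C@]3(C)[C@@H]2OC(=S)SC | intermediate
9 | 6‑OTBS, 7‑OH (top), Δ8(9) allylic alcohol | C[C@@]12CC(O[Si](C(C)C)(C(C)C)C(C)C)=CC(C)(C)[C@@H]1[C@H](O[Si](C)(C)C(C)(C)C)[C@H](O)C(C)=C2 | intermediate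
10 | (2E)‑3‑methylpent‑2‑en‑4‑yn‑1‑ol | OC/C=C(\C)C#C | starting material
11 | (2E)‑3‑methylpenta‑2,4‑dien‑1‑ol | OC/C=C(\C)C=C | intermediate
12 | (3E)‑5‑bromo‑3‑methylpenta‑1,3‑diene | BrC/C=C(\C)C=C | intermediate
13 | 7‑O‑[(2E)‑3‑methylpenta‑2,4‑dienyl] ether of 9 | C[C@@]12CC(O[Si](C(C)C)(C(C)C)C(C)C)=CC(C)(C)[C@@H]1[C@H](O[Si](C)(C)C(C)(C)C)[C@H](OC/C=C(\C)C=C)C(C)=C2 | intermediate
14 | [2,3]‑Wittig product, (11S)‑dienyl carbinol on C9 (top), Δ7 | C[C@@]12CC(O[Si](C(C)C)(C(C)C)C(C)C)=CC(C)(C)[C@@H]1[C@H](O[Si](C)(C)C(C)(C)C)C=C(C)[C@@H]2[C@@H](O)/C=C(\C)C=C | intermediate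
15 | threo 12,13‑epoxide of 14 | C[C@@]12CC(O[Si](C(C)C)(C(C)C)C(C)C)=CC(C)(C)[C@@H]1[C@H](O[Si](C)(C)C(C)(C)C)C=C(C)[C@@H]2[C@@H](O)[C@@H]3O[C@@]3(C)C=C | intermediate
16 | (11S,13R)‑11,13‑diol | C[C@@]12CC(O[Si](C(C)C)(C(C)C)C(C)C)=CC(C)(C)[C@@H]1[C@H](O[Si](C)(C)C(C)(C)C)C=C(C)[C@@H]2[C@@H](O)C[C@@](C)(O)C=C | intermediate
17 | 11,13‑bis‑TES ether of 16 | C[C@@]12CC(O[Si](C(C)C)(C(C)C)C(C)C)=CC(C)(C)[C@@H]1[C@H](O[Si](C)(C)C(C)(C)C)C=C(C)[C@@H]2[C@@H](O[Si](CC)(CC)CC)C[C@@](C)(O[Si](CC)(CC)CC)C=C | intermediate
18 | seco C2 triisopropylsilyl ester / C3 aldehyde | C[C@@]1(CC(=O)O[Si](C(C)C)(C(C)C)C(C)C)[C@H](C(C)(C)C=O)[C@H](O[Si](C)(C)C(C)(C)C)C=C(C)[C@@H]1[C@@H](O[Si](CC)(CC)CC)C[C@@](C)(O[Si](CC)(CC)CC)C=C | intermediate (not isolated)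
19 | seco C2 triisopropylsilyl ester / C3 acid | C[C@@]1(CC(=O)O[Si](C(C)C)(C(C)C)C(C)C)[C@H](C(C)(C)C(=O)O)[C@H](O[Si](C)(C)C(C)(C)C)C=C(C)[C@@H]1[C@@H](O[Si](CC)(CC)CC)C[C@@](C)(O[Si](CC)(CC)CC)C=C | intermediate (not isolated)
20 | 2,3‑seco diacid | C[C@@]1(CC(=O)O)[C@H](C(C)(C)C(=O)O)[C@H](O[Si](C)(C)C(C)(C)C)C=C(C)[C@@H]1[C@@H](O[Si](CC)(CC)CC)C[C@@](C)(O[Si](CC)(CC)CC)C=C | intermediate
21 | 7‑iodo 8,2‑lactone | C[C@@]12CC(=O)O[C@@](C)([C@H](I)[C@@H](O[Si](C)(C)C(C)(C)C)[C@H]1C(C)(C)C(=O)O)[C@@H]2[C@@H](O[Si](CC)(CC)CC)C[C@@](C)(O[Si](CC)(CC)CC)C=C | intermediate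
22 | 6‑O‑TBS‑11,13‑bis‑O‑TES target | C[C@@]12CC(=O)O[C@@](C)(C[C@@H](O[Si](C)(C)C(C)(C)C)[C@H]1C(C)(C)C(=O)O)[C@@H]2[C@@H](O[Si](CC)(CC)CC)C[C@@](C)(O[Si](CC)(CC)CC)C=C | intermediate
23 | CNP0297019.1 | C=C[C@](C)(O)C[C@H](O)[C@@H]1[C@]2(C)CC(=O)O[C@@]1(C)C[C@@H](O)[C@H]2C(C)(C)C(=O)O | target

## Step count and uncertain steps

Total: 18 steps. Longest linear sequence: 16 steps (steps 1–7 and 10–18); the side‑chain bromide takes 2 steps (8, 9).

**Step 2 (key step).** Most likely failure: the cycloaddition is too slow, because the cis‑methyl group of 2 disfavours the s‑cis conformer; the diene is then consumed by oligomerisation or the reaction stops at the open Michael adduct, and enantioselectivity erodes at the higher temperature needed. Fallback: 2 and 3 are combined with an achiral promoter (BF3·OEt2, CH2Cl2, −78 °C, or heat) to give 4 as the racemate, i.e. together with its enantiomer F1. Luche reduction as in step 3 gives 5 together with its enantiomer F2. Lipase‑catalysed transesterification with vinyl acetate (enzyme chosen so that the unwanted antipode reacts at its accessible C6 hydroxyl) converts F2 into its 6‑O‑acetate F3, and chromatographic separation returns to the route at 5.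

**Step 7.** Most likely failure: the C7 alkoxy radical fragments (C6–C7 β‑scission towards the silyloxy‑stabilised C6 radical) or abstracts hydrogen intramolecularly before it is reduced. Fallback without an oxygen radical: from 7, Dess–Martin oxidation of the C9 hydroxyl gives the α,β‑epoxy ketone F4; Wharton transposition (hydrazine hydrate, AcOH, MeOH) then gives the C8=C9 alkene and the top‑face C7 hydroxyl, returning at 9.

**Step 11.** Most likely failure: loss of simple diastereoselectivity at C11 (dienyl group endo), a competing [1,2]‑shift at higher temperature, or E/Z scrambling of the pentadienyl anion. Fallback for C11 by reagent control: from 13, the rearrangement mixture containing the 11‑epimer F5 is oxidised (Dess–Martin periodinane, NaHCO3) to the dienone F6, which is reduced with borane under oxazaborolidine (CBS) catalysis, returning at 14.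

**Step 15.** Most likely failure: over‑oxidation, i.e. competing cleavage of the C7=C8 alkene or the vinyl group once the enol ether is consumed. Fallback by epoxidation and glycol‑type cleavage: from 17, Rubottom oxidation (dimethyldioxirane, acetone/CH2Cl2, −78 °C, then aqueous AcOH) gives the ring‑A acyloin F7 (C2 ketone, C3 hydroxyl, either epimer). Sodium periodate cleaves it to the acid aldehyde F8, and Pinnick oxidation returns at 20.

**Step 18.** Most likely failure: acid‑promoted closure of the C3 acid onto the freed 6‑OH (γ‑lactone), acyl migration of the lactone to O6 or O11, or incomplete cleavage of the hindered C6 silyl ether. Fallback that unveils the acid last under neutral conditions: from 22, alkylation of the carboxylate (allyl bromide, Cs2CO3, DMF) gives the allyl ester F9; HF·pyridine then gives the triol allyl ester F10; Pd(PPh3)4 with morpholine in THF at room temperature removes the allyl group, returning at 23.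

## Further compounds

F1 | step 2 | enantiomer of 4 | C[C@]12CC(O[Si](C(C)C)(C(C)C)C(C)C)=CC(C)(C)[C@H]1C(=O)C=C(C)C2=O
F2 | step 2 | enantiomer of 5 | C[C@]12CC(O[Si](C(C)C)(C(C)C)C(C)C)=CC(C)(C)[C@H]1[C@@H](O)C=C(C)[C@H]2O
F3 | step 2 | 6‑O‑acetate of F2 | C[C@]12CC(O[Si](C(C)C)(C(C)C)C(C)C)=CC(C)(C)[C@H]1[C@@H](OC(C)=O)C=C(C)[C@H]2O
F4 | step 7 | 9‑ketone of 7 (α,β‑epoxy ketone) | C[C@@]12CC(O[Si](C(C)C)(C(C)C)C(C)C)=CC(C)(C)[C@@H]1[C@H](O[Si](C)(C)C(C)(C)C)[C@@H]3O[C@]3(C)C2=O
F5 | step 11 | 11‑epimer of 14 | C[C@@]12CC(O[Si](C(C)C)(C(C)C)C(C)C)=CC(C)(C)[C@@H]1[C@H](O[Si](C)(C)C(C)(C)C)C=C(C)[C@@H]2[C@H](O)/C=C(\C)C=C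
F6 | step 11 | 11‑ketone of 14 (dienone) | C[C@@]12CC(O[Si](C(C)C)(C(C)C)C(C)C)=CC(C)(C)[C@@H]1[C@H](O[Si](C)(C)C(C)(C)C)C=C(C)[C@@H]2C(=O)/C=C(\C)C=C
F7 | step 15 | ring‑A acyloin (C2 ketone, C3 hydroxyl, C3 epimers) | C[C@@]12CC(=O)C(O)C(C)(C)[C@@H]1[C@H](O[Si](C)(C)C(C)(C)C)C=C(C)[C@@H]2[C@@H](O[Si](CC)(CC)CC)C[C@@](C)(O[Si](CC)(CC)CC)C=C
F8 | step 15 | seco C2 acid / C3 aldehyde | C[C@@]1(CC(=O)O)[C@H](C(C)(C)C=O)[C@H](O[Si](C)(C)C(C)(C)C)C=C(C)[C@@H]1[C@@H](O[Si](CC)(CC)CC)C[C@@](C)(O[Si](CC)(CC)CC)C=C
F9 | step 18 | allyl ester of 22 | C[C@@]12CC(=O)O[C@@](C)(C[C@@H](O[Si](C)(C)C(C)(C)C)[C@H]1C(C)(C)C(=O)OCC=C)[C@@H]2[C@@H](O[Si](CC)(CC)CC)C[C@@](C)(O[Si](CC)(CC)CC)C=C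
F10 | step 18 | allyl ester of 23 | C[C@@]12CC(=O)O[C@@](C)(C[C@@H](O)[C@H]1C(C)(C)C(=O)OCC=C)[C@@H]2[C@@H](O)C[C@@](C)(O)C=C
A1 | alternative 1 | 8,10‑bis‑epimer of 23 (seco‑lactone with the trans‑labdane ring configuration) | C=C[C@](C)(O)C[C@H](O)[C@@H]1[C@@]2(C)CC(=O)O[C@]1(C)C[C@@H](O)[C@H]2C(C)(C)C(=O)O
A2 | alternative 2 | dilactone of 23 (additional C3→O6 γ‑lactone) | C[C@@]12CC(=O)O[C@@](C)(C[C@H]3OC(=O)C(C)(C)[C@@H]13)[C@@H]2[C@@H](O)C[C@@](C)(O)C=C
A3 | alternative 3 | bicyclo[3.2.1]octan‑6‑one with a C2–C8 bond in place of the lactone oxygen | C[C@@]12CC(=O)[C@@](C)(C[C@@H](O)[C@H]1C(C)(C)C(=O)O)[C@@H]2[C@@H](O)C[C@@](C)(O)C=C
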